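**Retrosynthetic overview**
- The target comes from global O-debenzylation of a tri-O-benzyl isoflavone. The pyranone (ring C) is the only ring formed, closed from a β-ketoacetal; rings A and B are carried as benzenoids throughout.
- The β-ketoacetal comes from oxidative 1,2-aryl migration (Tl(NO3)3, MeOH) of a 2'-hydroxychalcone.
- The chalcone comes from an intermolecular Claisen–Schmidt aldol condensation (key C–C bond) of 4-benzyloxy-2-hydroxyacetophenone (ring A) with the pentasubstituted ring B benzaldehyde.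
- The ring B aldehyde comes from Sonogashira coupling of 2-methylbut-3-yn-2-ol with an ortho-iodobenzaldehyde, then alkyne hydrogenation; the iodide from phenol-directed ortho-iodination and O-methylation.
- The hydroxy-aldehyde comes from 2,4-dihydroxybenzaldehyde by benzylation, Dakin-type oxidation, temporary O-allylation, Vilsmeier formylation and deallylation.

Assumption: kwakhurin hydrate has no stereocentre, so "single enantiomer" means the achiral compound itself; the only stereo-element in the route is the (E)-alkene of the chalcone, and racemic intermediates lose their stereocentres later.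

**Step 1**
Reactants: 1 2,4-dihydroxybenzaldehyde
Product: 2 2,4-bis(benzyloxy)benzaldehyde
Conditions: BnBr (2.3 equiv), K2CO3 (3 equiv), DMF, 60 °C
Reagents that add atoms: benzyl bromide, BrCc1ccccc1
Why: Williamson ether synthesis in warm DMF alkylates both phenols (including the hydrogen-bonded 2-OH), installing hydrogenolysis-labile protection for the two future ring B phenols.

**Step 2**
Reactants: 2 2,4-bis(benzyloxy)benzaldehyde
Product: 4 2,4-bis(benzyloxy)phenol, via aryl formate 3 (not isolated)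
Conditions: mCPBA (1.3 equiv), CH2Cl2, 0 °C to rt; aq. NaHCO3/Na2S2O3 wash; then K2CO3 (cat.), MeOH, rt
Reagents that add atoms: meta-chloroperbenzoic acid (mCPBA), OOC(=O)c1cccc(Cl)c1
Why: Baeyer–Villiger (Dakin-type) oxidation, in which the electron-rich 2,4-dialkoxyaryl group migrates in preference to hydrogen and the resulting formate is methanolysed to the phenol.

**Step 3**
Reactants: 4 2,4-bis(benzyloxy)phenol
Product: 5 1-(allyloxy)-2,4-bis(benzyloxy)benzene
Conditions: allyl bromide (1.3 equiv), K2CO3, acetone, reflux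
Reagents that add atoms: allyl bromide, C=CCBr
Why: Williamson etherification gives an allyl ether that keeps the ring electron-rich for formylation and can later be removed without touching the benzyl ethers.

**Step 4**
Reactants: 5 1-(allyloxy)-2,4-bis(benzyloxy)benzene
Product: 7 5-(allyloxy)-2,4-bis(benzyloxy)benzaldehyde, via iminium salt 6 (not isolated)
Conditions: POCl3 (1.5 equiv), DMF, 0 °C to 60 °C; then aq. NaOAc, rt
Reagents that add atoms: N,N-dimethylformamide, CN(C)C=O; water, O
Why: Vilsmeier–Haack formylation attacks the one position that is para to one benzyloxy group and ortho to the other (the same selectivity that turns 1,2,4-trimethoxybenzene into 2,4,5-trimethoxybenzaldehyde), and the iminium salt is hydrolysed on work-up.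

**Step 5**
Reactants: 7 5-(allyloxy)-2,4-bis(benzyloxy)benzaldehyde
Product: 8 2,4-bis(benzyloxy)-5-hydroxybenzaldehyde
Conditions: Pd(PPh3)4 (2 mol%), K2CO3 (3 equiv), MeOH, rt
Reagents that add atoms: none
Why: Tsuji–Trost-type deallylation, in which zerovalent palladium ionises the aryl allyl ether to a π-allyl complex that is captured by methoxide, leaving the benzyl ethers and the aldehyde untouched.

**Step 6**
Reactants: 8 2,4-bis(benzyloxy)-5-hydroxybenzaldehyde
Product: 9 4,6-bis(benzyloxy)-3-hydroxy-2-iodobenzaldehyde (the 6-iodo derivative of 8, renumbered)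
Conditions: iodine (1.05 equiv), NaHCO3 (2 equiv), THF/H2O, 0 °C to rt
Reagents that add atoms: iodine, [I][I]
Why: Electrophilic aromatic iodination of the phenoxide, which directs to its only free ortho/para position, the carbon between OH and CHO (the site at which isovanillin is halogenated).

**Step 7**
Reactants: 9 4,6-bis(benzyloxy)-3-hydroxy-2-iodobenzaldehyde
Product: 10 4,6-bis(benzyloxy)-2-iodo-3-methoxybenzaldehyde
Conditions: MeI (2 equiv), K2CO3, DMF, rt
Reagents that add atoms: iodomethane, CI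
Why: Williamson O-methylation of the only free phenol installs the methoxy group of ring B.

**Step 8**
Reactants: 10 4,6-bis(benzyloxy)-2-iodo-3-methoxybenzaldehyde; 11 2-methylbut-3-yn-2-ol
Product: 12 4,6-bis(benzyloxy)-2-(3-hydroxy-3-methylbut-1-yn-1-yl)-3-methoxybenzaldehyde
Conditions: PdCl2(PPh3)2 (3 mol%), CuI (5 mol%), Et3N/THF, 50 °C
Reagents that add atoms: none
Why: Sonogashira coupling, helped by the ortho-formyl group activating the aryl iodide and by the linear alkyne tolerating two ortho substituents.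

**Step 9**
Reactants: 12 4,6-bis(benzyloxy)-2-(3-hydroxy-3-methylbut-1-yn-1-yl)-3-methoxybenzaldehyde
Product: 13 4,6-bis(benzyloxy)-2-(3-hydroxy-3-methylbutyl)-3-methoxybenzaldehyde
Conditions: H2 (1 atm), 10% Pd/C, Ph2S (0.01 equiv), EtOAc, rt
Reagents that add atoms: none
Why: Chemoselective catalytic hydrogenation over sulfide-poisoned Pd/C saturates the alkyne while the poison suppresses hydrogenolysis of the aryl benzyl ethers and reduction of the aromatic aldehyde.

**Step 10**
Reactants: 14 2,4-dihydroxyacetophenone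
Product: 15 1-[4-(benzyloxy)-2-hydroxyphenyl]ethan-1-one
Conditions: BnBr (1.05 equiv), K2CO3 (1.2 equiv), acetone, reflux
Reagents that add atoms: benzyl bromide, BrCc1ccccc1
Why: Williamson etherification is selective for the 4-OH because the 2-OH is held in a hydrogen bond to the ketone, and that free 2-OH later becomes the ring oxygen.

**Step 11**
Reactants: 13 4,6-bis(benzyloxy)-2-(3-hydroxy-3-methylbutyl)-3-methoxybenzaldehyde; 15 1-[4-(benzyloxy)-2-hydroxyphenyl]ethan-1-one
Product: 17 (E)-1-[4-(benzyloxy)-2-hydroxyphenyl]-3-[4,6-bis(benzyloxy)-2-(3-hydroxy-3-methylbutyl)-3-methoxyphenyl]prop-2-en-1-one, via aldol ketol 16 (not isolated)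
Conditions: KOH (50% aq., 10 equiv), EtOH, rt, 48–72 h; then dilute HCl to pH 5 at 0 °C
Reagents that add atoms: none
Why: Claisen–Schmidt (crossed aldol) condensation, in which the aldehyde has no α-hydrogen so only the acetophenone enolate adds, and E1cB dehydration of the ketol gives the conjugated (E)-enone as the thermodynamic alkene.

**Step 12**
Reactants: 17 (E)-1-[4-(benzyloxy)-2-hydroxyphenyl]-3-[4,6-bis(benzyloxy)-2-(3-hydroxy-3-methylbutyl)-3-methoxyphenyl]prop-2-en-1-one
Product: 18 1-[4-(benzyloxy)-2-hydroxyphenyl]-2-[4,6-bis(benzyloxy)-2-(3-hydroxy-3-methylbutyl)-3-methoxyphenyl]-3,3-dimethoxypropan-1-one (racemic)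
Conditions: Tl(NO3)3·3H2O (1.2 equiv), MeOH/CH(OMe)3 (1:1), rt, 2–4 h
Reagents that add atoms: methanol, CO
Why: Oxidative 1,2-aryl migration (oxythallation of the enone by trivalent thallium, then shift of the electron-rich ring B aryl from C-β to C-α with loss of TlNO3), the classical chalcone-to-isoflavone rearrangement, giving a racemic α-stereocentre that is destroyed in the next step.

**Step 13**
Reactants: 18 1-[4-(benzyloxy)-2-hydroxyphenyl]-2-[4,6-bis(benzyloxy)-2-(3-hydroxy-3-methylbutyl)-3-methoxyphenyl]-3,3-dimethoxypropan-1-one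
Product: 19 7-(benzyloxy)-3-[4,6-bis(benzyloxy)-2-(3-hydroxy-3-methylbutyl)-3-methoxyphenyl]-4H-chromen-4-one
Conditions: 10% aq. HCl, MeOH/THF, 50 °C, 1–2 h
Reagents that add atoms: none
Why: Acid-catalysed cyclocondensation, in which the 2-hydroxyl of ring A attacks the acetal carbon and two molecules of methanol are lost to give the aromatic 4-pyranone (ring C), under conditions mild enough for the saturated tertiary alcohol and the benzyl ethers.

**Step 14**
Reactants: 19 7-(benzyloxy)-3-[4,6-bis(benzyloxy)-2-(3-hydroxy-3-methylbutyl)-3-methoxyphenyl]-4H-chromen-4-one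
Product: 20 kwakhurin hydrate, 3-[4,6-dihydroxy-2-(3-hydroxy-3-methylbutyl)-3-methoxyphenyl]-7-hydroxy-4H-chromen-4-one
Conditions: H2 (1 atm), 10% Pd/C, EtOAc/MeOH (1:1), rt, stopped at complete debenzylation
Reagents that add atoms: none
Why: Hydrogenolysis of the three aryl benzyl ethers under neutral conditions frees the phenols without endangering the tertiary alcohol, and the vinylogous-ester C2=C3 bond is reduced much more slowly.

**Compound list**
1 | 2,4-dihydroxybenzaldehyde | O=Cc1ccc(O)cc1O | starting material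
2 | 2,4-bis(benzyloxy)benzaldehyde | O=Cc1ccc(OCc2ccccc2)cc1OCc1ccccc1 | intermediate
3 | 2,4-bis(benzyloxy)phenyl formate (aryl formate, formed in the flask) | O=COc1ccc(OCc2ccccc2)cc1OCc1ccccc1 | intermediate
4 | 2,4-bis(benzyloxy)phenol | Oc1ccc(OCc2ccccc2)cc1OCc1ccccc1 | intermediate
5 | 1-(allyloxy)-2,4-bis(benzyloxy)benzene | C=CCOc1ccc(OCc2ccccc2)cc1OCc1ccccc1 | intermediate
6 | N-[5-(allyloxy)-2,4-bis(benzyloxy)benzylidene]-N-methylmethanaminium chloride (iminium salt, formed in the flask) | C[N+](C)=Cc1cc(OCC=C)c(OCc2ccccc2)cc1OCc1ccccc1.[Cl-] | intermediate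
7 | 5-(allyloxy)-2,4-bis(benzyloxy)benzaldehyde | O=Cc1cc(OCC=C)c(OCc2ccccc2)cc1OCc1ccccc1 | intermediate
8 | 2,4-bis(benzyloxy)-5-hydroxybenzaldehyde | O=Cc1cc(O)c(OCc2ccccc2)cc1OCc1ccccc1 | intermediate
9 | 4,6-bis(benzyloxy)-3-hydroxy-2-iodobenzaldehyde | O=Cc1c(I)c(O)c(OCc2ccccc2)cc1OCc1ccccc1 | intermediate
10 | 4,6-bis(benzyloxy)-2-iodo-3-methoxybenzaldehyde | O=Cc1c(I)c(OC)c(OCc2ccccc2)cc1OCc1ccccc1 | intermediate
11 | 2-methylbut-3-yn-2-ol | C#CC(C)(C)O | starting material
12 | 4,6-bis(benzyloxy)-2-(3-hydroxy-3-methylbut-1-yn-1-yl)-3-methoxybenzaldehyde | O=Cc1c(C#CC(C)(C)O)c(OC)c(OCc2ccccc2)cc1OCc1ccccc1 | intermediate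
13 | 4,6-bis(benzyloxy)-2-(3-hydroxy-3-methylbutyl)-3-methoxybenzaldehyde | O=Cc1c(CCC(C)(C)O)c(OC)c(OCc2ccccc2)cc1OCc1ccccc1 | intermediate
14 | 2,4-dihydroxyacetophenone | CC(=O)c1ccc(O)cc1O | starting material
15 | 1-[4-(benzyloxy)-2-hydroxyphenyl]ethan-1-one | CC(=O)c1ccc(OCc2ccccc2)cc1O | intermediate
16 | 1-[4-(benzyloxy)-2-hydroxyphenyl]-3-[4,6-bis(benzyloxy)-2-(3-hydroxy-3-methylbutyl)-3-methoxyphenyl]-3-hydroxypropan-1-one (aldol ketol, racemic, formed in the flask) | O=C(CC(O)c1c(CCC(C)(C)O)c(OC)c(OCc2ccccc2)cc1OCc1ccccc1)c1ccc(OCc2ccccc2)cc1O | intermediate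
17 | (E)-1-[4-(benzyloxy)-2-hydroxyphenyl]-3-[4,6-bis(benzyloxy)-2-(3-hydroxy-3-methylbutyl)-3-methoxyphenyl]prop-2-en-1-one | O=C(/C=C/c1c(CCC(C)(C)O)c(OC)c(OCc2ccccc2)cc1OCc1ccccc1)c1ccc(OCc2ccccc2)cc1O | intermediate
18 | 1-[4-(benzyloxy)-2-hydroxyphenyl]-2-[4,6-bis(benzyloxy)-2-(3-hydroxy-3-methylbutyl)-3-methoxyphenyl]-3,3-dimethoxypropan-1-one (racemic) | COC(OC)C(C(=O)c1ccc(OCc2ccccc2)cc1O)c1c(CCC(C)(C)O)c(OC)c(OCc2ccccc2)cc1OCc1ccccc1 | intermediate
19 | 7-(benzyloxy)-3-[4,6-bis(benzyloxy)-2-(3-hydroxy-3-methylbutyl)-3-methoxyphenyl]-4H-chromen-4-one | O=c1c(-c2c(CCC(C)(C)O)c(OC)c(OCc3ccccc3)cc2OCc2ccccc2)coc2cc(OCc3ccccc3)ccc12 | intermediate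
20 | kwakhurin hydrate | COc1c(O)cc(O)c(-c2coc3cc(O)ccc3c2=O)c1CCC(C)(C)O | target

**Step count and risks**
Total steps: 14. Longest linear sequence: 13 steps (1 to 20 through steps 1–9 and 11–14); the ring A branch is one step (step 10).

Most likely to fail:

Step 6 (iodination). The carbon between the two benzyloxy groups, or ipso attack at the formyl-bearing carbon, could compete with the phenoxide-directed site. The fallback sets out from 7 and uses the allyl group instead of discarding it. Aromatic Claisen rearrangement (PhNEt2, 190 °C) can only deliver allyl to the single free ortho carbon and gives 2-allyl-4,6-bis(benzyloxy)-3-hydroxybenzaldehyde F1. Methylation (MeI, K2CO3, DMF) gives 2-allyl-4,6-bis(benzyloxy)-3-methoxybenzaldehyde F2. Cross-metathesis with 2-methylbut-2-ene (second-generation Grubbs catalyst RuCl2(=CHPh)(PCy3)(H2IMes), CH2Cl2, 40 °C) gives 4,6-bis(benzyloxy)-3-methoxy-2-(3-methylbut-2-en-1-yl)benzaldehyde F3. Markovnikov oxymercuration–demercuration (Hg(OAc)2, THF/H2O, 0 °C; then NaBH4, aq. NaOH), which also reduces the aldehyde, gives 4-[3,5-bis(benzyloxy)-2-(hydroxymethyl)-6-methoxyphenyl]-2-methylbutan-2-ol F4. Selective benzylic oxidation with MnO2 (CH2Cl2, rt) then comes back to the route at 13, bypassing steps 5–9.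

Step 11 (aldol condensation). The aldehyde is di-ortho-substituted and electron-rich, and the ketone reacts as a phenoxide, so the reversible hydroxide-mediated condensation may stall. The fallback sets out from 15 and makes the C–C bond kinetically. LiN(SiMe3)2 (2.2 equiv, THF, −78 °C) gives the phenoxide–enolate dianion, which adds irreversibly to 13 (directed aldol addition); the ketol 16 is now isolated. Acetylation (Ac2O, Et3N, DMAP, CH2Cl2, 0 °C) gives 2-{3-acetoxy-3-[4,6-bis(benzyloxy)-2-(3-hydroxy-3-methylbutyl)-3-methoxyphenyl]propanoyl}-5-(benzyloxy)phenyl acetate F5. E1cB elimination of acetic acid with DBU (CH2Cl2, rt) gives 5-(benzyloxy)-2-{(E)-3-[4,6-bis(benzyloxy)-2-(3-hydroxy-3-methylbutyl)-3-methoxyphenyl]prop-2-enoyl}phenyl acetate F6. Methanolysis of the phenolic acetate (K2CO3, MeOH, rt) comes back to the route at 17.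

Step 12 (oxidative rearrangement). The twisted 2,6-disubstituted, very electron-rich ring B may be oxidised by Tl(NO3)3, or the free 2'-OH may divert the reaction to an aurone. The fallback sets out from 17 and changes the substrate class. Intramolecular oxa-Michael cyclisation (NaOAc, EtOH, reflux) gives racemic 7-(benzyloxy)-2-[4,6-bis(benzyloxy)-2-(3-hydroxy-3-methylbutyl)-3-methoxyphenyl]chroman-4-one F7. Oxidative 2,3-aryl shift of this flavanone with PhI(OH)OTs (MeCN, 60 °C) comes back to the route at 19, bypassing 18 and step 13.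

**Further compounds**
F1 | step 6 | 2-allyl-4,6-bis(benzyloxy)-3-hydroxybenzaldehyde | O=Cc1c(CC=C)c(O)c(OCc2ccccc2)cc1OCc1ccccc1
F2 | step 6 | 2-allyl-4,6-bis(benzyloxy)-3-methoxybenzaldehyde | O=Cc1c(CC=C)c(OC)c(OCc2ccccc2)cc1OCc1ccccc1
F3 | step 6 | 4,6-bis(benzyloxy)-3-methoxy-2-(3-methylbut-2-en-1-yl)benzaldehyde | O=Cc1c(CC=C(C)C)c(OC)c(OCc2ccccc2)cc1OCc1ccccc1
F4 | step 6 | 4-[3,5-bis(benzyloxy)-2-(hydroxymethyl)-6-methoxyphenyl]-2-methylbutan-2-ol | OCc1c(CCC(C)(C)O)c(OC)c(OCc2ccccc2)cc1OCc1ccccc1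
F5 | step 11 | 2-{3-acetoxy-3-[4,6-bis(benzyloxy)-2-(3-hydroxy-3-methylbutyl)-3-methoxyphenyl]propanoyl}-5-(benzyloxy)phenyl acetate (racemic) | CC(=O)OC(CC(=O)c1ccc(OCc2ccccc2)cc1OC(C)=O)c1c(CCC(C)(C)O)c(OC)c(OCc2ccccc2)cc1OCc1ccccc1
F6 | step 11 | 5-(benzyloxy)-2-{(E)-3-[4,6-bis(benzyloxy)-2-(3-hydroxy-3-methylbutyl)-3-methoxyphenyl]prop-2-enoyl}phenyl acetate | CC(=O)Oc1cc(OCc2ccccc2)ccc1C(=O)/C=C/c1c(CCC(C)(C)O)c(OC)c(OCc2ccccc2)cc1OCc1ccccc1
F7 | step 12 | 7-(benzyloxy)-2-[4,6-bis(benzyloxy)-2-(3-hydroxy-3-methylbutyl)-3-methoxyphenyl]chroman-4-one (racemic) | O=C1CC(c2c(CCC(C)(C)O)c(OC)c(OCc3ccccc3)cc2OCc2ccccc2)Oc2cc(OCc3ccccc3)ccc12
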